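**Strategy**

Numbering: C1 (tertiary carbinol bearing C7H2OBz), C2 (OAc), C3 (OBz), C4=C5, C6 (OH). C1 and C2 carry trans oxygens and C4=C5 lies across the ring, so C4=C5 is stored as an endo cyclopentadiene adduct of a quinone, whose norbornene roofs the concave face. Alkaline peroxide then epoxidises the C1=C2 enedione alkene from the convex face only, forming both C–O bonds, the oxirane and two stereocentres at once; cycloreversion later returns C4=C5. The precursor is the enantioenriched tricyclic enedione (C3, C6 ketones) with a silyloxymethyl group at C1, preferred to an ester so that the enolate has no leaving group and the later acetate opening at C2 is hydroxyl-directed.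

Key step: step 4

Remark: the C1–C7 numbering above is kept for the tricyclic compounds ("convex" is the face of the six-membered ring that carries the ring-fusion hydrogens); the (S)-catalyst of step 3 is assigned from the usual coordination model of protonated oxazaborolidines, and its mirror image would be used if the model pointed the wrong way.

**Route**

Step 1
Reactants: 1 2,5-dimethoxybenzyl alcohol; 2 tert-butyl(chloro)diphenylsilane
Product: 3 tert-butyl[(2,5-dimethoxybenzyl)oxy]diphenylsilane
Conditions: TBDPSCl (1.1 equiv), imidazole (2 equiv), DMF, rt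
Reagents that add atoms: tert-butyl(chloro)diphenylsilane (2), CC(C)(C)[Si](Cl)(c1ccccc1)c1ccccc1
Why: Imidazole-promoted O-silylation of the only hydroxyl; the tert-butyldiphenylsilyl ether is chosen because, unlike an ester, it is no leaving group and survives aqueous tetravalent cerium, the acidic cycloaddition catalyst and alkaline peroxide, yet can be removed later to uncover a directing hydroxyl.

Step 2
Reactants: 3 tert-butyl[(2,5-dimethoxybenzyl)oxy]diphenylsilane
Product: 4 2-{[tert-butyl(diphenyl)silyl]oxymethyl}-1,4-benzoquinone
Conditions: (NH4)2Ce(NO3)6 (2.5 equiv), MeCN–H2O (2:1), 0 °C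
Reagents that add atoms: water, O
Why: Oxidative demethylation of the 1,4-dimethoxyarene by two one-electron oxidations with (NH4)2Ce(NO3)6 (ipso attack of water, loss of methanol) gives the para-quinone, and the bulky silyl ether should tolerate the brief acidic contact at 0 °C.

Step 3
Reactants: 4 2-{[tert-butyl(diphenyl)silyl]oxymethyl}-1,4-benzoquinone; 5 cyclopenta-1,3-diene
Product: 6 endo adduct (4aS,5R,8S,8aR)-2-{[tert-butyl(diphenyl)silyl]oxymethyl}-4a,5,8,8a-tetrahydro-5,8-methanonaphthalene-1,4-dione
Conditions: (S)-1-(2-methylphenyl)-3,3-diphenyltetrahydro-1H,3H-pyrrolo[1,2-c][1,3,2]oxazaborole (C24H24BNO, 20 mol %), HN(SO2CF3)2 (20 mol %), cyclopentadiene (3 equiv, added slowly), CH2Cl2, −78 °C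
Reagents that add atoms: cyclopenta-1,3-diene (5), C1=CCC=C1
Why: Enantioselective Diels–Alder reaction under protonated oxazaborolidine catalysis: the unsubstituted C4=C5 alkene is the more reactive dienophile, boron should bind the more basic and less crowded C3 carbonyl syn to C4–H, and cyclopentadiene then adds endo (Alder rule) to the face not covered by the catalyst aryl group, which sets C4, C5 and both bridgeheads in one step.

Step 4
Reactants: 6 endo adduct (4aS,5R,8S,8aR)-2-{[tert-butyl(diphenyl)silyl]oxymethyl}-4a,5,8,8a-tetrahydro-5,8-methanonaphthalene-1,4-dione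
Product: 8 convex-face C1–C2 epoxy diketone, via hydroperoxy enolate 7 (not isolated)
Conditions: 30% aq. H2O2, Na2CO3, acetone–H2O, 0 °C
Reagents that add atoms: hydrogen peroxide, OO
Why: Weitz–Scheffer nucleophilic epoxidation: hydroperoxide anion adds in conjugate fashion to the unsubstituted C2 terminus of the C1=C2 enedione alkene to give the C1=C6 enolate 7, whose C1 then attacks the proximal peroxide oxygen and expels hydroxide. The closest known reaction is the alkaline hydrogen peroxide epoxidation of cyclopentadiene–quinone adducts, which takes place on the convex face. The oxirane is closed in the 3-exo-tet mode on the O–O bond. Both new stereocentres, C1 and C2, are controlled by the cis-fused norbornene installed in step 3: it roofs the concave face of the six-membered ring, so the oxygen enters at C2 from the convex side and, since a three-membered ring can only be cis-fused, is delivered to C1 on the same side. The step needs one face of C1=C2 and reaction at this alkene only; the cage secures the first, and the nucleophilic oxidant, which ignores the electron-rich norbornene alkene, secures the second. The silyl ether at C7 leaves enolate 7 without a leaving group to eject or an ester to cleave, and carbonate at 0 °C should keep enolisation at C4/C5 slower than epoxidation.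

Step 5
Reactants: 8 convex-face C1–C2 epoxy diketone
Product: 9 tricyclic epoxy diol (C3–OH and C6–OH on the concave face, trans to the oxirane oxygen)
Conditions: NaBH4 (2.5 equiv), CeCl3·7H2O (2 equiv), MeOH–CH2Cl2, −78 → −20 °C
Reagents that add atoms: none
Why: Luche reduction: in the cage both ketones can only be reached by hydride from the convex face, so the C3 and C6 hydroxyls end up on the concave face, anti to the oxirane (C6 already as in the target), and the cerium-buffered borohydride should leave epoxide and silyl ether untouched.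

Step 6
Reactants: 9 tricyclic epoxy diol; 10 benzoic acid
Product: 11 tricyclic C3 benzoate (C3–OBz now on the convex, oxirane face; C6–OH still concave)
Conditions: BzOH (1.5 equiv), PPh3 (1.5 equiv), DIAD (1.5 equiv), THF, 0 °C → rt
Reagents that add atoms: benzoic acid (10), O=C(O)c1ccccc1
Why: Mitsunobu esterification (SN2 with inversion): the C3 carbinol, flanked only by CH groups, is activated and displaced by benzoate from the open convex face, which turns its oxygen to the oxirane side as the target requires, whereas the C6 carbinol next to the fully substituted C1 and its bulky silyloxymethyl arm is neopentyl-like and should stay free.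

Step 7
Reactants: 11 tricyclic C3 benzoate
Product: 12 (1S,2R,3R,6R)-1-{[tert-butyl(diphenyl)silyl]oxymethyl}-1,2-epoxy-6-hydroxycyclohex-4-en-3-yl benzoate
Conditions: Ph2O, 250 °C, 30 min, Ar stream
Reagents that add atoms: none
Why: Retro-Diels–Alder cycloreversion, well precedented for oxygenated norbornene-fused cyclohexanes at this temperature: cyclopentadiene distils off, the C4=C5 alkene is released, and none of the stereocentres C1, C2, C3 and C6 takes part.

Step 8
Reactants: 12 (1S,2R,3R,6R)-1-{[tert-butyl(diphenyl)silyl]oxymethyl}-1,2-epoxy-6-hydroxycyclohex-4-en-3-yl benzoate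
Product: 13 (1S,2R,3R,6R)-1,2-epoxy-6-hydroxy-1-(hydroxymethyl)cyclohex-4-en-3-yl benzoate
Conditions: HF·pyridine, pyridine, THF, 0 °C → rt
Reagents that add atoms: none
Why: Fluoride-induced Si–O cleavage under buffered, slightly acidic conditions frees the primary C7 hydroxyl without forming an alkoxide, so neither Payne rearrangement of the epoxy alcohol nor benzoate migration is expected.

Step 9
Reactants: 13 (1S,2R,3R,6R)-1,2-epoxy-6-hydroxy-1-(hydroxymethyl)cyclohex-4-en-3-yl benzoate; 14 acetic acid
Product: 15 (1S,2S,3R,6R)-3-(benzoyloxy)-1,6-dihydroxy-1-(hydroxymethyl)cyclohex-4-en-2-yl acetate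
Conditions: AcOH (3 equiv), Ti(OiPr)4 (1.5 equiv), CH2Cl2, rt; aq. tartaric acid work-up
Reagents that add atoms: acetic acid (14), CC(=O)O
Why: Ti(OiPr)4-mediated opening of a 2,3-epoxy alcohol by a carboxylic acid at the carbon remote from the carbinol: the freely rotating C7 alkoxide and the oxirane oxygen bind titanium, acetate attacks the secondary C2 from the face opposite the oxirane (inversion) and not the fully substituted C1, which gives the trans C1–OH/C2–OAc pair, while the C3 benzoate on the oxirane face cannot take part.

Step 10
Reactants: 15 (1S,2S,3R,6R)-3-(benzoyloxy)-1,6-dihydroxy-1-(hydroxymethyl)cyclohex-4-en-2-yl acetate; 16 benzoyl chloride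
Product: 17 [(1S,2S,3R,6R)-2-acetoxy-3-(benzoyloxy)-1,6-dihydroxycyclohex-4-en-1-yl]methyl benzoate (target)
Conditions: BzCl (1.1 equiv), 2,4,6-collidine, CH2Cl2, −40 → 0 °C
Reagents that add atoms: benzoyl chloride (16), O=C(Cl)c1ccccc1
Why: Chemoselective acylation: one equivalent of benzoyl chloride with a hindered weak base at low temperature esterifies the primary C7 hydroxyl much faster than the secondary C6 hydroxyl beside the quaternary C1 or the tertiary C1 hydroxyl, and these mild conditions should not move the C2 acetate.

**Compound list**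

1 | 2,5-dimethoxybenzyl alcohol | COc1ccc(OC)c(CO)c1 | starting material
2 | tert-butyl(chloro)diphenylsilane | CC(C)(C)[Si](Cl)(c1ccccc1)c1ccccc1 | starting material
3 | tert-butyl[(2,5-dimethoxybenzyl)oxy]diphenylsilane | COc1ccc(OC)c(CO[Si](c2ccccc2)(c2ccccc2)C(C)(C)C)c1 | intermediate
4 | 2-{[tert-butyl(diphenyl)silyl]oxymethyl}-1,4-benzoquinone | O=C1C=CC(=O)C(CO[Si](c2ccccc2)(c2ccccc2)C(C)(C)C)=C1 | intermediate
5 | cyclopenta-1,3-diene (freshly cracked) | C1=CCC=C1 | starting material
6 | endo adduct (4aS,5R,8S,8aR)-2-{[tert-butyl(diphenyl)silyl]oxymethyl}-4a,5,8,8a-tetrahydro-5,8-methanonaphthalene-1,4-dione; C3 and C6 are the ketones, C1 carries C7, ring-fusion hydrogens at C4 and C5 cis and exo | O=C1[C@H]2[C@H]3C=C[C@H](C3)[C@H]2C(=O)C(CO[Si](c2ccccc2)(c2ccccc2)C(C)(C)C)=C1 | intermediate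
7 | hydroperoxy enolate: sodium C1=C6 enolate of 6 carrying OOH on C2 on the convex face (not isolated) | [Na+].O=C1[C@H]2[C@H]3C=C[C@H](C3)[C@H]2C([O-])=C(CO[Si](c2ccccc2)(c2ccccc2)C(C)(C)C)[C@@H]1OO | intermediate
8 | convex-face C1–C2 epoxy diketone: 6 with an oxirane across C1–C2, its oxygen cis to the ring-fusion hydrogens and anti to the norbornene | O=C1[C@H]2[C@H]3C=C[C@H](C3)[C@H]2C(=O)[C@]2(CO[Si](c3ccccc3)(c3ccccc3)C(C)(C)C)O[C@H]12 | intermediate
9 | tricyclic epoxy diol: 8 with both ketones reduced, C3–OH and C6–OH on the concave face (trans to the oxirane oxygen) | O[C@H]1[C@H]2[C@H]3C=C[C@H](C3)[C@H]2[C@@H](O)[C@]2(CO[Si](c3ccccc3)(c3ccccc3)C(C)(C)C)O[C@H]12 | intermediate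
10 | benzoic acid | O=C(O)c1ccccc1 | starting material
11 | tricyclic C3 benzoate: 9 with C3 inverted, C3–OBz on the convex (oxirane) face, C6–OH concave | O=C(c1ccccc1)O[C@@H]1[C@H]2[C@H]3C=C[C@H](C3)[C@H]2[C@@H](O)[C@]2(CO[Si](c3ccccc3)(c3ccccc3)C(C)(C)C)O[C@H]12 | intermediate
12 | (1S,2R,3R,6R)-1-{[tert-butyl(diphenyl)silyl]oxymethyl}-1,2-epoxy-6-hydroxycyclohex-4-en-3-yl benzoate | O=C(c1ccccc1)O[C@@H]1C=C[C@@H](O)[C@]2(CO[Si](c3ccccc3)(c3ccccc3)C(C)(C)C)O[C@H]12 | intermediate
13 | (1S,2R,3R,6R)-1,2-epoxy-6-hydroxy-1-(hydroxymethyl)cyclohex-4-en-3-yl benzoate | O=C(c1ccccc1)O[C@@H]1C=C[C@@H](O)[C@]2(CO)O[C@H]12 | intermediate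
14 | acetic acid | CC(=O)O | starting material
15 | (1S,2S,3R,6R)-3-(benzoyloxy)-1,6-dihydroxy-1-(hydroxymethyl)cyclohex-4-en-2-yl acetate | CC(=O)O[C@H]1[C@H](OC(=O)c2ccccc2)C=C[C@@H](O)[C@@]1(O)CO | intermediate
16 | benzoyl chloride | O=C(Cl)c1ccccc1 | starting material
17 | [(1S,2S,3R,6R)-2-acetoxy-3-(benzoyloxy)-1,6-dihydroxycyclohex-4-en-1-yl]methyl benzoate | CC(=O)O[C@H]1[C@H](OC(=O)c2ccccc2)C=C[C@@H](O)[C@@]1(O)COC(=O)c1ccccc1 | target

**Totals**

Total step count: 10. Longest linear sequence: 10 steps (1 → 17).

**Steps most likely to fail**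

Step 3. The risk is insufficient enantiofacial discrimination: the catalyst may bind both quinone carbonyls, and the uncatalysed cycloaddition may compete. The fallback sets out from 4 and 5. Without catalyst (CH2Cl2, 0 °C) they should give the endo adduct as a racemate, that is 6 together with its mirror image, the (4aR,5S,8R,8aS)-adduct F1. The two antipodes would be separated by preparative chromatography on cellulose tris(3,5-dimethylphenylcarbamate) (supercritical CO2/iPrOH). The route is rejoined at 6.

Step 9. The risk is transfer of the acetyl group from the C2 oxygen to the free primary C7 hydroxyl, or sluggish opening, in the titanium-bound polyol. The fallback sets out from 13. The primary hydroxyl would be benzoylated first (BzCl, 2,4,6-collidine, CH2Cl2, −40 °C) to give [(1S,2R,3R,6R)-3-(benzoyloxy)-1,2-epoxy-6-hydroxycyclohex-4-en-1-yl]methyl benzoate F3. The oxirane would then be opened without metal assistance by acetate in buffered medium (CsOAc, AcOH, DMF, 70 °C). This is an SN2 attack at the less substituted C2 with inversion, and no alkoxide is present that could trigger Payne rearrangement. The fallback arrives directly at 17.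

Step 6. The risk is incomplete differentiation of the two concave hydroxyls, or elimination or no reaction because the carbinol is crowded inside the cage. The fallback sets out from 9. Cycloreversion would be carried out first (Ph2O, 250 °C) to give (1S,2R,3S,6R)-1-{[tert-butyl(diphenyl)silyl]oxymethyl}-1,2-epoxycyclohex-4-ene-3,6-diol F2. Its C3 hydroxyl is then an unhindered allylic carbinol, while C6 remains next to the quaternary C1. Mitsunobu esterification (BzOH, PPh3, DIAD, THF, 0 °C) at C3 with inversion rejoins the route at 12.

**Further compounds**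

F1 | step 3 | (4aR,5S,8R,8aS)-2-{[tert-butyl(diphenyl)silyl]oxymethyl}-4a,5,8,8a-tetrahydro-5,8-methanonaphthalene-1,4-dione (mirror image of 6) | O=C1[C@@H]2[C@@H]3C=C[C@@H](C3)[C@@H]2C(=O)C(CO[Si](c2ccccc2)(c2ccccc2)C(C)(C)C)=C1
F2 | step 6 | (1S,2R,3S,6R)-1-{[tert-butyl(diphenyl)silyl]oxymethyl}-1,2-epoxycyclohex-4-ene-3,6-diol | O[C@H]1C=C[C@@H](O)[C@]2(CO[Si](c3ccccc3)(c3ccccc3)C(C)(C)C)O[C@H]12
F3 | step 9 | [(1S,2R,3R,6R)-3-(benzoyloxy)-1,2-epoxy-6-hydroxycyclohex-4-en-1-yl]methyl benzoate | O=C(c1ccccc1)O[C@@H]1C=C[C@@H](O)[C@]2(COC(=O)c3ccccc3)O[C@H]12
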